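**Retrosynthetic overview**
1. Target 15 ← flavonol 11 (5,7-dihydroxy, 8-OMOM, three benzyl ethers) by 7-O-methylation, MOM cleavage, 8-O-acetylation and hydrogenolysis.
2. Ring A of 11 ← pyranone ester 8 + ethyl acetate: C7–C8 by acetylation of the CH2(OMOM) dienolate, C5–C6 by Claisen closure onto the C3 ester. Ring A is formed last.
3. 8 ← 3,6-dibromopyranone 5 by site-selective Suzuki coupling at C6 (ring B attached), then methoxycarbonylation of C3–Br.
4. 5 ← kojic acid by C6 bromination, O-benzylation, MOM protection and C3 bromination. Ring C is bought.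
5. Feature: ring C of the target with its 3-oxygen, C4=O and the oxygen-bearing C8 on C8a (O1, C2, C3–O, C4=O, C4a, C8a, C8–O) is the kojic acid skeleton. Only C5, C6, C7 and the aryl ring have to be added.

Key step: step 7

Remark: pyranones 1–10 are numbered as in kojic acid (C2 bears the CH2O group, C4 is the carbonyl, C5 the ring oxygen substituent, C6 the bromine or aryl group); 11–15 carry flavone numbering. The C8 oxygen is carried as a MOM ether, which tolerates bromine, palladium and amide bases and leaves no benzylic cation on cleavage. Compound 10 is racemic at its CH(OMOM) centre, which disappears on aromatisation.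

**Step 1**
Reactants: 1 kojic acid
Product: 2 6-bromo-5-hydroxy-2-(hydroxymethyl)-4H-pyran-4-one
Conditions: NBS (1.05 equiv), DMF, 0 °C to rt
Reagents that add atoms: N-bromosuccinimide, O=C1CCC(=O)N1Br
Why: Electrophilic bromination of the enolic, phenol-like pyranone occurs at C6, ortho to the free 5-OH, the usual site of electrophilic substitution in kojic acid.

**Step 2**
Reactants: 2 6-bromo-5-hydroxy-2-(hydroxymethyl)-4H-pyran-4-one
Product: 3 5-(benzyloxy)-6-bromo-2-(hydroxymethyl)-4H-pyran-4-one
Conditions: BnBr (1.1 equiv), K2CO3 (1.5 equiv), DMF, rt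
Reagents that add atoms: benzyl bromide, BrCc1ccccc1
Why: Williamson etherification in which carbonate ionises only the acidic enolic 5-OH, so the primary alcohol stays free and the C6 bromide is not displaced.

**Step 3**
Reactants: 3 5-(benzyloxy)-6-bromo-2-(hydroxymethyl)-4H-pyran-4-one
Product: 4 5-(benzyloxy)-6-bromo-2-[(methoxymethoxy)methyl]-4H-pyran-4-one
Conditions: MOMCl (1.5 equiv), i-Pr2NEt (2 equiv), CH2Cl2, 0 °C to rt
Reagents that add atoms: chloromethyl methyl ether, COCCl
Why: Standard acetal protection of a primary alcohol with MOMCl and a hindered amine.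

**Step 4**
Reactants: 4 5-(benzyloxy)-6-bromo-2-[(methoxymethoxy)methyl]-4H-pyran-4-one
Product: 5 5-(benzyloxy)-3,6-dibromo-2-[(methoxymethoxy)methyl]-4H-pyran-4-one
Conditions: Br2 (1.1 equiv), pyridine (3 equiv), CH2Cl2, 0 °C to rt
Reagents that add atoms: bromine, BrBr
Why: Electrophilic α-bromination of a vinylogous ester (as in the 3-bromination of chromones) at C3, the only ring C–H and the β-carbon of the O1–C2=C3 enol ether, with pyridine trapping HBr so the MOM acetal survives.

**Step 5**
Reactants: 5 5-(benzyloxy)-3,6-dibromo-2-[(methoxymethoxy)methyl]-4H-pyran-4-one; 6 3,4-bis(benzyloxy)phenylboronic acid (1.05 equiv)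
Product: 7 5-(benzyloxy)-6-[3,4-bis(benzyloxy)phenyl]-3-bromo-2-[(methoxymethoxy)methyl]-4H-pyran-4-one
Conditions: Pd(PPh3)4 (5 mol %), K3PO4 (2 equiv), 1,4-dioxane/H2O 10:1, 60 °C
Reagents that add atoms: none
Why: Suzuki–Miyaura coupling in which zerovalent palladium should insert selectively into C6–Br, a vinylogous acyl bromide next to the ring oxygen with one ortho substituent, while the electron-richer, doubly flanked α-bromide at C3 stays, as in the β-selective couplings of α,β-dibromo enones and butenolides.

**Step 6**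
Reactants: 7 5-(benzyloxy)-6-[3,4-bis(benzyloxy)phenyl]-3-bromo-2-[(methoxymethoxy)methyl]-4H-pyran-4-one
Product: 8 methyl 5-(benzyloxy)-6-[3,4-bis(benzyloxy)phenyl]-2-[(methoxymethoxy)methyl]-4-oxo-4H-pyran-3-carboxylate
Conditions: CO (1 atm), Pd(OAc)2 (5 mol %), Xantphos (4,5-bis(diphenylphosphino)-9,9-dimethylxanthene, 6 mol %), Et3N (3 equiv), MeOH/toluene 1:2, 80 °C
Reagents that add atoms: carbon monoxide, [C-]#[O+]; methanol, CO
Why: Palladium-catalysed alkoxycarbonylation of an alkenyl bromide (oxidative addition, CO insertion, methanolysis of the acylpalladium), for which the wide-bite-angle ligand allows atmospheric CO pressure.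

**Step 7**
Reactants: 8 methyl 5-(benzyloxy)-6-[3,4-bis(benzyloxy)phenyl]-2-[(methoxymethoxy)methyl]-4-oxo-4H-pyran-3-carboxylate; 9 ethyl acetate (1.2 equiv)
Product: 11 3-(benzyloxy)-2-[3,4-bis(benzyloxy)phenyl]-5,7-dihydroxy-8-(methoxymethoxy)-4H-chromen-4-one, via methyl ketone 10 (not isolated)
Conditions: LiN(i-Pr)2 (1.05 equiv), THF, −78 °C; EtOAc, −78 to −20 °C; LiN(i-Pr)2 (2.5 equiv), −78 to 0 °C; AcOH, then aq. NH4Cl
Reagents that add atoms: none
Why: Proposed new method: LiN(i-Pr)2 removes a proton from the CH2(OMOM) group of 8, which is vinylogous to both the ring carbonyl and the ester, and the lithium dienolate is C-acetylated there by ethyl acetate (C7–C8), the liberated ethoxide converting ketone 10 into its enolate so the acylation is not reversed; the second charge of base then deprotonates the acetyl CH3 to a dianion whose terminal carbanion attacks the neighbouring C3 ester (C5–C6), methoxide leaves and the cyclohexadienone tautomerises to the 5,7-dihydroxy arene. The closest known reaction types are the lateral acylation of lithiated 2-alkyl-4-pyranones and o-toluates with esters and the base-induced Claisen cyclisation of 2-acetonylbenzoates to naphthalene-1,3-diols, here joined in one operation on a pyranone ester. Ring A closes in a 6-(enolexo)-exo-trig Claisen condensation, and no stereocentre is formed. The step needs acylation at the exocyclic carbon and not at C3 of the dienolate, which is secured because C3 is fully substituted and an adduct there cannot regain the pyranone. It also needs C-attack and not O-attack on the ester, which the carbanion character of the dianion terminus favours; an enol lactone, if formed, would be reopened by the alkoxides present, the aromatic bis-phenoxide being the thermodynamic sink. The ring C4=O is not attacked because it is a vinylogous ester carbonyl that shares the enolate charge.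

**Step 8**
Reactants: 11 3-(benzyloxy)-2-[3,4-bis(benzyloxy)phenyl]-5,7-dihydroxy-8-(methoxymethoxy)-4H-chromen-4-one
Product: 12 3-(benzyloxy)-2-[3,4-bis(benzyloxy)phenyl]-5-hydroxy-7-methoxy-8-(methoxymethoxy)-4H-chromen-4-one
Conditions: MeI (1.1 equiv), K2CO3 (1.2 equiv), acetone, rt
Reagents that add atoms: iodomethane, CI
Why: Williamson methylation under weak base is selective for the more acidic, non-chelated 7-OH, the 5-OH being held in a hydrogen bond to C4=O, as is standard for 5,7-dihydroxyflavones.

**Step 9**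
Reactants: 12 3-(benzyloxy)-2-[3,4-bis(benzyloxy)phenyl]-5-hydroxy-7-methoxy-8-(methoxymethoxy)-4H-chromen-4-one
Product: 13 3-(benzyloxy)-2-[3,4-bis(benzyloxy)phenyl]-5,8-dihydroxy-7-methoxy-4H-chromen-4-one
Conditions: 3 M HCl, MeOH/THF, 45 °C, under argon
Reagents that add atoms: none
Why: Acid-catalysed acetal cleavage (transacetalisation to dimethoxymethane) removes the aryl MOM ether while benzyl and methyl ethers are inert, and argon guards the 5,8-hydroquinone against oxidation.

**Step 10**
Reactants: 13 3-(benzyloxy)-2-[3,4-bis(benzyloxy)phenyl]-5,8-dihydroxy-7-methoxy-4H-chromen-4-one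
Product: 14 3-(benzyloxy)-2-[3,4-bis(benzyloxy)phenyl]-5-hydroxy-7-methoxy-4-oxo-4H-chromen-8-yl acetate
Conditions: Ac2O (1.1 equiv), pyridine, CH2Cl2, 0 °C
Reagents that add atoms: acetic anhydride, CC(=O)OC(C)=O
Why: O-Acylation with one equivalent of anhydride takes the free 8-phenol, whereas the 5-OH is deactivated by its chelate to C4=O and is acetylated only under forcing conditions.

**Step 11**
Reactants: 14 3-(benzyloxy)-2-[3,4-bis(benzyloxy)phenyl]-5-hydroxy-7-methoxy-4-oxo-4H-chromen-8-yl acetate
Product: 15 gossypetin 7-methyl ether 8-acetate, 2-(3,4-dihydroxyphenyl)-3,5-dihydroxy-7-methoxy-4-oxo-4H-chromen-8-yl acetate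
Conditions: H2 (1 atm), 10% Pd/C, EtOAc/THF, rt
Reagents that add atoms: none
Why: Hydrogenolysis of the three benzyl ethers over palladium in a non-nucleophilic solvent leaves the aryl acetate, the methyl ether and the flavone C2=C3 bond untouched and should give the target, which has no stereocentre.

**Compound list**
1 | kojic acid, 5-hydroxy-2-(hydroxymethyl)-4H-pyran-4-one | OCc1cc(=O)c(O)co1 | starting material
2 | 6-bromo-5-hydroxy-2-(hydroxymethyl)-4H-pyran-4-one | OCc1cc(=O)c(O)c(Br)o1 | intermediate
3 | 5-(benzyloxy)-6-bromo-2-(hydroxymethyl)-4H-pyran-4-one | OCc1cc(=O)c(OCc2ccccc2)c(Br)o1 | intermediate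
4 | 5-(benzyloxy)-6-bromo-2-[(methoxymethoxy)methyl]-4H-pyran-4-one | COCOCc1cc(=O)c(OCc2ccccc2)c(Br)o1 | intermediate
5 | 5-(benzyloxy)-3,6-dibromo-2-[(methoxymethoxy)methyl]-4H-pyran-4-one | COCOCc1c(Br)c(=O)c(OCc2ccccc2)c(Br)o1 | intermediate
6 | 3,4-bis(benzyloxy)phenylboronic acid | OB(O)c1ccc(OCc2ccccc2)c(OCc2ccccc2)c1 | starting material
7 | 5-(benzyloxy)-6-[3,4-bis(benzyloxy)phenyl]-3-bromo-2-[(methoxymethoxy)methyl]-4H-pyran-4-one | COCOCc1c(Br)c(=O)c(OCc2ccccc2)c(-c2ccc(OCc3ccccc3)c(OCc3ccccc3)c2)o1 | intermediate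
8 | methyl 5-(benzyloxy)-6-[3,4-bis(benzyloxy)phenyl]-2-[(methoxymethoxy)methyl]-4-oxo-4H-pyran-3-carboxylate | COC(=O)c1c(COCOC)oc(-c2ccc(OCc3ccccc3)c(OCc3ccccc3)c2)c(OCc2ccccc2)c1=O | intermediate
9 | ethyl acetate | CCOC(C)=O | starting material
10 | methyl 5-(benzyloxy)-6-[3,4-bis(benzyloxy)phenyl]-2-[1-(methoxymethoxy)-2-oxopropyl]-4-oxo-4H-pyran-3-carboxylate (racemic; present in the flask as its lithium enolate, not isolated) | COC(=O)c1c(C(OCOC)C(C)=O)oc(-c2ccc(OCc3ccccc3)c(OCc3ccccc3)c2)c(OCc2ccccc2)c1=O | intermediate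
11 | 3-(benzyloxy)-2-[3,4-bis(benzyloxy)phenyl]-5,7-dihydroxy-8-(methoxymethoxy)-4H-chromen-4-one | Oc1cc(O)c2c(=O)c(OCc3ccccc3)c(-c3ccc(OCc4ccccc4)c(OCc4ccccc4)c3)oc2c1OCOC | intermediate
12 | 3-(benzyloxy)-2-[3,4-bis(benzyloxy)phenyl]-5-hydroxy-7-methoxy-8-(methoxymethoxy)-4H-chromen-4-one | COc1cc(O)c2c(=O)c(OCc3ccccc3)c(-c3ccc(OCc4ccccc4)c(OCc4ccccc4)c3)oc2c1OCOC | intermediate
13 | 3-(benzyloxy)-2-[3,4-bis(benzyloxy)phenyl]-5,8-dihydroxy-7-methoxy-4H-chromen-4-one | COc1cc(O)c2c(=O)c(OCc3ccccc3)c(-c3ccc(OCc4ccccc4)c(OCc4ccccc4)c3)oc2c1O | intermediate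
14 | 3-(benzyloxy)-2-[3,4-bis(benzyloxy)phenyl]-5-hydroxy-7-methoxy-4-oxo-4H-chromen-8-yl acetate | COc1cc(O)c2c(=O)c(OCc3ccccc3)c(-c3ccc(OCc4ccccc4)c(OCc4ccccc4)c3)oc2c1OC(C)=O | intermediate
15 | gossypetin 7-methyl ether 8-acetate | COc1cc(O)c2c(=O)c(O)c(-c3ccc(O)c(O)c3)oc2c1OC(C)=O | target

**Step count**
Total: 11 steps. Longest linear sequence: 11 steps (1 to 15).

**Steps most likely to fail**

Step 7. The stabilised dienolate may be acylated only sluggishly by the enolisable ester. The ketone enolate may close through oxygen to an enol lactone. Excess amide base may consume ethyl acetate by self-condensation. The fallback sets out from 8 and comes back at 11, and it uses known reaction types only. Compound 8 would be deprotonated with LiN(SiMe3)2 (1.1 equiv, THF, −78 °C) and acylated with N-methoxy-N-methylacetamide. The stable tetrahedral chelate releases the ketone only on acidic work-up, so one equivalent of base suffices and methyl ketone 10 would be isolated. In a separate operation 10 would be cyclised with NaOMe in MeOH/THF (rt to 50 °C), the classical alkoxide Claisen closure of 2-acetonylbenzoates under thermodynamic control. Any enol lactone is reopened by methoxide and the aromatic resorcinolate is the sink, which should give 11. This fallback makes no compound outside the list (F0).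

Step 5. Oxidative addition may occur at both C–Br bonds, leading to coupling at C3 or double coupling. The fallback sets out from 4 and comes back at 8, and it replaces positional selectivity by selectivity through halogen identity. Compound 4 would be chlorinated at C3 with N-chlorosuccinimide (DMF, 50 °C) to give 5-(benzyloxy)-6-bromo-3-chloro-2-[(methoxymethoxy)methyl]-4H-pyran-4-one F1. Coupling of F1 with 6 under the step 5 conditions can then engage only the C–Br bond and should give 5-(benzyloxy)-6-[3,4-bis(benzyloxy)phenyl]-3-chloro-2-[(methoxymethoxy)methyl]-4H-pyran-4-one F2. The alkenyl chloride of F2 would be methoxycarbonylated with a more electron-rich catalyst (Pd(OAc)2, 1,3-bis(dicyclohexylphosphino)propane bis(tetrafluoroborate), K2CO3, CO 1 atm, MeOH/DMSO, 110 °C) to give 8.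

Step 6. CO-saturated palladium may insert too slowly into the hindered C3–Br bond, so that hydrodebromination takes over. The fallback sets out from 7 and comes back at 8, and it builds the ester carbon by cross-coupling without CO followed by oxidation. Compound 7 would be coupled with potassium vinyltrifluoroborate (PdCl2(dppf), Cs2CO3, THF/H2O, 70 °C) to give 5-(benzyloxy)-6-[3,4-bis(benzyloxy)phenyl]-3-ethenyl-2-[(methoxymethoxy)methyl]-4H-pyran-4-one F3. Lemieux–Johnson cleavage (OsO4 cat., NaIO4, 2,6-lutidine, dioxane/H2O) should give 5-(benzyloxy)-6-[3,4-bis(benzyloxy)phenyl]-2-[(methoxymethoxy)methyl]-4-oxo-4H-pyran-3-carbaldehyde F4. Pinnick oxidation (NaClO2, NaH2PO4, 2-methyl-2-butene, t-BuOH/H2O) should give 5-(benzyloxy)-6-[3,4-bis(benzyloxy)phenyl]-2-[(methoxymethoxy)methyl]-4-oxo-4H-pyran-3-carboxylic acid F5. Esterification of F5 with Me3SiCHN2 in MeOH/toluene gives 8.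

**Further compounds**
F0 | step 7 | none | none
F1 | step 5 | 5-(benzyloxy)-6-bromo-3-chloro-2-[(methoxymethoxy)methyl]-4H-pyran-4-one | COCOCc1c(Cl)c(=O)c(OCc2ccccc2)c(Br)o1
F2 | step 5 | 5-(benzyloxy)-6-[3,4-bis(benzyloxy)phenyl]-3-chloro-2-[(methoxymethoxy)methyl]-4H-pyran-4-one | COCOCc1c(Cl)c(=O)c(OCc2ccccc2)c(-c2ccc(OCc3ccccc3)c(OCc3ccccc3)c2)o1
F3 | step 6 | 5-(benzyloxy)-6-[3,4-bis(benzyloxy)phenyl]-3-ethenyl-2-[(methoxymethoxy)methyl]-4H-pyran-4-one | COCOCc1c(C=C)c(=O)c(OCc2ccccc2)c(-c2ccc(OCc3ccccc3)c(OCc3ccccc3)c2)o1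
F4 | step 6 | 5-(benzyloxy)-6-[3,4-bis(benzyloxy)phenyl]-2-[(methoxymethoxy)methyl]-4-oxo-4H-pyran-3-carbaldehyde | COCOCc1c(C=O)c(=O)c(OCc2ccccc2)c(-c2ccc(OCc3ccccc3)c(OCc3ccccc3)c2)o1
F5 | step 6 | 5-(benzyloxy)-6-[3,4-bis(benzyloxy)phenyl]-2-[(methoxymethoxy)methyl]-4-oxo-4H-pyran-3-carboxylic acid | COCOCc1c(C(=O)O)c(=O)c(OCc2ccccc2)c(-c2ccc(OCc3ccccc3)c(OCc3ccccc3)c2)o1
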